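**Plan**

1. Retrosynthesis: the two benzyl ethers on ring B are removed last. Ring C is opened at O1–C2 (oxa-Michael addition, C3 set by protonation) and then at C4–C4a (1,3-acyl shift), which turns the isoflavanone into the phloroglucinol mono-ester of a 2-arylacrylic acid.
2. The 2-arylacrylate is cut at its carboxyl carbon (alkyne methoxycarbonylation), at the alkyne (aldehyde homologation) and at the aryl–prenyl bond (Stille coupling), back to 3-bromo-4,5-dihydroxybenzaldehyde. The epoxide is traced to the prenyl olefin.
3. Forward: ring B is elaborated first, epoxide included (steps 1 to 6), and joined to ring A as an ester (step 7). Ring C is then built in one operation: photo-Fries acyl shift to a 2-aryl-1-(2,4,6-trihydroxyphenyl)propenone, then catalytic asymmetric 6-endo oxa-Michael addition with protonation. Hydrogenolysis ends the route.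
4. Enabling feature: ring A is 1,3,5-trioxygenated (O1 on C8a, OH on C5 and C7). In the phloroglucinol ester the carbons that become C4a, C6 and C8 are therefore equivalent, and so are the two hydroxyls flanking the new ketone (one becomes O1, the other 5-OH). C2 is an unsubstituted CH2 and can be offered as the terminal carbon of an enone. The light-driven acyl shift needs no acid or base, so the sensitive epoxide can be in place before ring C exists.
5. Stereochemistry: the epoxide carbon (R) comes from Shi epoxidation of the prenyl olefin with the D-fructose-derived ketone (reagent control). C3 (S) comes from catalyst-controlled protonation of the enolate formed in the ring closure and is kept by avoiding base afterwards.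

Key step: step 8

Assumption: the facial sense of proton delivery by the cinchona squaramide cannot be predicted with certainty. One calibration run settles the choice between the epi-quinidine- and epi-quinine-derived pseudo-enantiomers.

**Route**

Step 1
Reactants: 1 3-bromo-4,5-dihydroxybenzaldehyde
Product: 2 3,4-bis(benzyloxy)-5-bromobenzaldehyde
Conditions: BnBr, K2CO3, DMF, 60 °C
Reagents that add atoms: benzyl bromide, BrCc1ccccc1
Why: Double Williamson etherification of the two catechol hydroxyls by SN2 attack of the phenoxides on benzyl bromide; no stereocentre is involved.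

Step 2
Reactants: 2 3,4-bis(benzyloxy)-5-bromobenzaldehyde; 3 tributyl(3-methylbut-2-en-1-yl)stannane
Product: 4 3,4-bis(benzyloxy)-5-(3-methylbut-2-en-1-yl)benzaldehyde
Conditions: Pd(PPh3)4 (5 mol%), DMF, 100 °C
Reagents that add atoms: none
Why: Stille coupling (oxidative addition of the aryl bromide to zerovalent palladium, transmetalation, reductive elimination) should transfer the prenyl group through its tin-bearing carbon to give the linear 3-methylbut-2-enyl arene, with the aldehyde and benzyl ethers inert.

Step 3
Reactants: 4 3,4-bis(benzyloxy)-5-(3-methylbut-2-en-1-yl)benzaldehyde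
Product: 5 1,2-bis(benzyloxy)-5-ethynyl-3-(3-methylbut-2-en-1-yl)benzene
Conditions: dimethyl (1-diazo-2-oxopropyl)phosphonate, K2CO3, MeOH–THF, 0 °C to rt
Reagents that add atoms: dimethyl (1-diazo-2-oxopropyl)phosphonate, CC(=O)C(=[N+]=[N-])P(=O)(OC)OC
Why: Seyferth–Gilbert homologation in its Ohira–Bestmann form: methanolysis frees the diazomethylphosphonate anion, which converts the aldehyde into the terminal alkyne through an alkylidene carbene, leaving the prenyl olefin untouched.

Step 4
Reactants: 5 1,2-bis(benzyloxy)-5-ethynyl-3-(3-methylbut-2-en-1-yl)benzene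
Product: 6 methyl 2-[3,4-bis(benzyloxy)-5-(3-methylbut-2-en-1-yl)phenyl]prop-2-enoate
Conditions: CO (30 bar), Pd(OAc)2 (1 mol%), 2-(diphenylphosphino)pyridine, MsOH (cat.), MeOH, 50 °C
Reagents that add atoms: carbon monoxide, [C-]#[O+]; methanol, CO
Why: Palladium-catalysed Markovnikov methoxycarbonylation of a terminal arylalkyne, for which the pyridylphosphine/acid system is branched-selective, should give the 2-arylacrylate; the alkyne reacts far faster than the trisubstituted olefin.

Step 5
Reactants: 6 methyl 2-[3,4-bis(benzyloxy)-5-(3-methylbut-2-en-1-yl)phenyl]prop-2-enoate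
Product: 7 methyl 2-{3,4-bis(benzyloxy)-5-[((2R)-3,3-dimethyloxiran-2-yl)methyl]phenyl}prop-2-enoate
Conditions: D-fructose-derived Shi ketone (1,2:4,5-di-O-isopropylidene-β-D-erythro-hexo-2,3-diulo-2,6-pyranose, 30 mol%), KHSO5 (as 2KHSO5·KHSO4·K2SO4), K2CO3, Bu4NHSO4 (cat.), MeCN–CH2(OMe)2/aq. Na2B4O7 buffer, pH 10.5, 0 °C
Reagents that add atoms: potassium peroxymonosulfate, [K+].[O-]S(=O)(=O)OO
Why: Shi epoxidation: the chiral dioxirane attacks the electron-rich trisubstituted olefin much faster than the electron-poor acrylate, and the spiro transition state of the D-fructose-derived ketone should deliver oxygen to the face that gives the (R)-epoxide.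

Step 6
Reactants: 7 methyl 2-{3,4-bis(benzyloxy)-5-[((2R)-3,3-dimethyloxiran-2-yl)methyl]phenyl}prop-2-enoate
Product: 8 2-{3,4-bis(benzyloxy)-5-[((2R)-3,3-dimethyloxiran-2-yl)methyl]phenyl}prop-2-enoic acid
Conditions: LiOH·H2O, THF–H2O, 0 °C to rt; then AcOH to pH 5, 0 °C
Reagents that add atoms: lithium hydroxide, [Li+].[OH-]
Why: Saponification of the methyl ester by acyl substitution; the trisubstituted epoxide tolerates hydroxide, the weak-acid work-up should avoid epoxide opening, and the acid is used at once.

Step 7
Reactants: 8 2-{3,4-bis(benzyloxy)-5-[((2R)-3,3-dimethyloxiran-2-yl)methyl]phenyl}prop-2-enoic acid; 9 phloroglucinol (benzene-1,3,5-triol)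
Product: 10 3,5-dihydroxyphenyl 2-{3,4-bis(benzyloxy)-5-[((2R)-3,3-dimethyloxiran-2-yl)methyl]phenyl}prop-2-enoate
Conditions: 9 (5 equiv), DIC, DMAP (10 mol%), THF, 0 °C to rt
Reagents that add atoms: none
Why: Steglich esterification; the excess of the symmetric triol statistically favours the mono-ester, O-acylation prevails under DMAP catalysis, and the epoxide is inert to these neutral conditions.

Step 8
Reactants: 10 3,5-dihydroxyphenyl 2-{3,4-bis(benzyloxy)-5-[((2R)-3,3-dimethyloxiran-2-yl)methyl]phenyl}prop-2-enoate
Product: 12 (3S)-3-{3,4-bis(benzyloxy)-5-[((2R)-3,3-dimethyloxiran-2-yl)methyl]phenyl}-5,7-dihydroxychroman-4-one, via trihydroxyphenyl enone 11 (not isolated)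
Conditions: hν (300 nm), degassed PhMe–EtOAc, −20 °C, flow; then squaramide of 9-amino-9-deoxy-epi-quinidine or -epi-quinine and 3,5-bis(trifluoromethyl)aniline (10 mol%, the pseudo-enantiomer selected for 3S), −40 °C; AcOH quench
Reagents that add atoms: none
Why: Proposed new method: excitation of the aryl ester cleaves the ArO–C(=O) bond to a caged phenoxyl/2-arylacryloyl radical pair (a vinylic acyl radical that should not decarbonylate), which recombines at a ring carbon and tautomerises to enone 11, as in the known photo-Fries rearrangement of aryl acrylates and cinnamates that precedes base-induced chromanone formation. The added bifunctional catalyst then deprotonates the acidic acylphloroglucinol with its quinuclidine nitrogen while the squaramide N–H pair binds the C4 carbonyl; the flanking phenoxide adds to the terminal alkene carbon in a 6-endo-trig oxa-Michael addition that forms the O1–C2 bond and closes ring C, and the resulting enolate is protonated at C3 by the quinuclidinium ion held on one face. The closest known reactions are cinchona squaramide- or thiourea-catalysed oxa-Michael cyclisations of 2′-hydroxychalcones to flavanones and amine-catalysed conjugate addition with enantioselective protonation of 2-substituted acrylates; their combination on a 2-aryl enone to set an isoflavanone C3 centre is the untested part. The C3 stereocentre is therefore catalyst-controlled (proton delivery to the Re face of the enolate, priorities C4 > C2 > C1′, gives 3S), the remote epoxide centre being too distant to matter. Regiochemistry needs no control because ring A is threefold symmetric: ortho or para recombination gives the same 2,4,6-trihydroxyphenyl ketone, and the two hydroxyls flanking the ketone are equivalent, one becoming O1 and the other the chelated 5-OH. The selectivity that must be won is catalysed over uncatalysed cyclisation and over later enolisation of C3, which is addressed by generating 11 without base in the cold, running the closure at −40 °C with the acidic 7-OH buffering the amine, and quenching with AcOH before warming.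

Step 9
Reactants: 12 (3S)-3-{3,4-bis(benzyloxy)-5-[((2R)-3,3-dimethyloxiran-2-yl)methyl]phenyl}-5,7-dihydroxychroman-4-one
Product: 13 (3S)-3-{3,4-dihydroxy-5-[((2R)-3,3-dimethyloxiran-2-yl)methyl]phenyl}-5,7-dihydroxychroman-4-one
Conditions: H2 (1 atm), 5% Pd/C (neutral grade), EtOAc, rt; reversed-phase purification at neutral pH
Reagents that add atoms: none
Why: Hydrogenolysis of the two aryl benzyl ethers on palladium under neutral conditions; the non-benzylic trisubstituted epoxide, the chelated aryl ketone and the base-labile C3 centre should survive in the absence of acid and base.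

**Compound list**

1 | 3-bromo-4,5-dihydroxybenzaldehyde | O=Cc1cc(O)c(O)c(Br)c1 | starting material
2 | 3,4-bis(benzyloxy)-5-bromobenzaldehyde | O=Cc1cc(OCc2ccccc2)c(OCc2ccccc2)c(Br)c1 | intermediate
3 | tributyl(3-methylbut-2-en-1-yl)stannane | CCCC[Sn](CCCC)(CCCC)CC=C(C)C | starting material
4 | 3,4-bis(benzyloxy)-5-(3-methylbut-2-en-1-yl)benzaldehyde | O=Cc1cc(OCc2ccccc2)c(OCc2ccccc2)c(CC=C(C)C)c1 | intermediate
5 | 1,2-bis(benzyloxy)-5-ethynyl-3-(3-methylbut-2-en-1-yl)benzene | C#Cc1cc(OCc2ccccc2)c(OCc2ccccc2)c(CC=C(C)C)c1 | intermediate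
6 | methyl 2-[3,4-bis(benzyloxy)-5-(3-methylbut-2-en-1-yl)phenyl]prop-2-enoate | COC(=O)C(=C)c1cc(OCc2ccccc2)c(OCc2ccccc2)c(CC=C(C)C)c1 | intermediate
7 | methyl 2-{3,4-bis(benzyloxy)-5-[((2R)-3,3-dimethyloxiran-2-yl)methyl]phenyl}prop-2-enoate | CC1(C)O[C@@H]1Cc1cc(C(=C)C(=O)OC)cc(OCc2ccccc2)c1OCc1ccccc1 | intermediate
8 | 2-{3,4-bis(benzyloxy)-5-[((2R)-3,3-dimethyloxiran-2-yl)methyl]phenyl}prop-2-enoic acid | CC1(C)O[C@@H]1Cc1cc(C(=C)C(=O)O)cc(OCc2ccccc2)c1OCc1ccccc1 | intermediate
9 | phloroglucinol (benzene-1,3,5-triol) | Oc1cc(O)cc(O)c1 | starting material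
10 | 3,5-dihydroxyphenyl 2-{3,4-bis(benzyloxy)-5-[((2R)-3,3-dimethyloxiran-2-yl)methyl]phenyl}prop-2-enoate | CC1(C)O[C@@H]1Cc1cc(C(=C)C(=O)Oc2cc(O)cc(O)c2)cc(OCc2ccccc2)c1OCc1ccccc1 | intermediate
11 | 2-{3,4-bis(benzyloxy)-5-[((2R)-3,3-dimethyloxiran-2-yl)methyl]phenyl}-1-(2,4,6-trihydroxyphenyl)prop-2-en-1-one | CC1(C)O[C@@H]1Cc1cc(C(=C)C(=O)c2c(O)cc(O)cc2O)cc(OCc2ccccc2)c1OCc1ccccc1 | intermediate
12 | (3S)-3-{3,4-bis(benzyloxy)-5-[((2R)-3,3-dimethyloxiran-2-yl)methyl]phenyl}-5,7-dihydroxychroman-4-one | CC1(C)O[C@@H]1Cc1cc([C@H]2COc3cc(O)cc(O)c3C2=O)cc(OCc2ccccc2)c1OCc1ccccc1 | intermediate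
13 | (3S)-3-{3,4-dihydroxy-5-[((2R)-3,3-dimethyloxiran-2-yl)methyl]phenyl}-5,7-dihydroxychroman-4-one | CC1(C)O[C@@H]1Cc1cc([C@H]2COc3cc(O)cc(O)c3C2=O)cc(O)c1O | target

Total step count: 9. Longest linear sequence: 9 steps (1 to 13); compounds 3 and 9 are bought.

**Steps most likely to fail**

1. Step 8 (Proposed new method). What may go wrong: poor facial control in the C3 protonation, uncatalysed cyclisation of 11 before the catalyst is added, erosion of C3 by amine-mediated enolisation after ring closure, or inefficient acyl migration if the benzyloxy-bearing chromophore diverts the excitation.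
Fallback with known chemistry, setting out from 10 and returning at 12: 10 is irradiated as in step 8 and the crude enone 11 is cyclised with an achiral base (Et3N, 5 mol%, 0 °C), the established photo-Fries/oxa-Michael route to chromanones. Because the epoxide centre is fixed, this should give 12 together with its C3 epimer, (3R)-3-{3,4-bis(benzyloxy)-5-[((2R)-3,3-dimethyloxiran-2-yl)methyl]phenyl}-5,7-dihydroxychroman-4-one F1, as diastereomers. They are separated by preparative HPLC on a polysaccharide carbamate phase. F1 is returned to the epimer mixture with Et3N in EtOAc at rt, since C3 is an enolisable benzylic position, and recycled, so the material converges on 12.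

2. Step 9. What may go wrong: attack of the freshly liberated C4′ hydroxyl on the neighbouring epoxide (5-exo or 6-endo) on the catalyst surface, or hydrogenolytic opening of the epoxide.
Fallback setting out from 12 and returning at 13: 12 is treated with Et3SiH and Pd(OAc)2 (cat.) in CH2Cl2 with a trace of Et3N. Silane-mediated benzyl–oxygen cleavage should pass the catechol oxygens on as silyl ethers, giving (3S)-3-{5-[((2R)-3,3-dimethyloxiran-2-yl)methyl]-3,4-bis(triethylsilyloxy)phenyl}-5,7-dihydroxychroman-4-one F2 without a free ortho hydroxyl meeting the catalyst. The silyl groups are then removed in homogeneous solution with AcOH-buffered Bu4NF in THF at −40 °C to give 13.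

3. Step 7. What may go wrong: over-acylation of the triol, or conjugate addition of a phenol to the activated acrylate, lowering the return of mono-ester.
Fallback setting out from 9 and 8 and returning at 10: phloroglucinol 9 is desymmetrised on its own with TBSCl (2 equiv) and imidazole in DMF to 3,5-bis(tert-butyldimethylsilyloxy)phenol F3, which has a single free hydroxyl. Steglich coupling with 8 (DIC, DMAP, CH2Cl2) gives 3,5-bis(tert-butyldimethylsilyloxy)phenyl 2-{3,4-bis(benzyloxy)-5-[((2R)-3,3-dimethyloxiran-2-yl)methyl]phenyl}prop-2-enoate F4. AcOH-buffered Bu4NF (THF, −20 °C) then removes the aryl silyl ethers and returns 10.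

**Further compounds**

F1 | step 8 | (3R)-3-{3,4-bis(benzyloxy)-5-[((2R)-3,3-dimethyloxiran-2-yl)methyl]phenyl}-5,7-dihydroxychroman-4-one | CC1(C)O[C@@H]1Cc1cc([C@@H]2COc3cc(O)cc(O)c3C2=O)cc(OCc2ccccc2)c1OCc1ccccc1
F2 | step 9 | (3S)-3-{5-[((2R)-3,3-dimethyloxiran-2-yl)methyl]-3,4-bis(triethylsilyloxy)phenyl}-5,7-dihydroxychroman-4-one | CC1(C)O[C@@H]1Cc1cc([C@H]2COc3cc(O)cc(O)c3C2=O)cc(O[Si](CC)(CC)CC)c1O[Si](CC)(CC)CC
F3 | step 7 | 3,5-bis(tert-butyldimethylsilyloxy)phenol | CC(C)(C)[Si](C)(C)Oc1cc(O)cc(O[Si](C)(C)C(C)(C)C)c1
F4 | step 7 | 3,5-bis(tert-butyldimethylsilyloxy)phenyl 2-{3,4-bis(benzyloxy)-5-[((2R)-3,3-dimethyloxiran-2-yl)methyl]phenyl}prop-2-enoate | CC1(C)O[C@@H]1Cc1cc(C(=C)C(=O)Oc2cc(O[Si](C)(C)C(C)(C)C)cc(O[Si](C)(C)C(C)(C)C)c2)cc(OCc2ccccc2)c1OCc1ccccc1
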